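**Retrosynthetic overview**
1. The target comes from a C-4/C-6 diol by late acylation of C-6–OH; the C-10 tiglate is put on early. The diol comes from a β-hydroxy ketone, which comes from an isoxazoline.
2. Key ring: the seven-membered ring (C-5–C-6 bond, together with the C-4–O bond) closes in an intramolecular nitrile oxide–alkene [3+2] cycloaddition across a preformed cyclopentene; this fixes the cis 5/7 fusion.
3. Key bond before that: C-1–C-10, made by a [2,3]-Wittig rearrangement of a tertiary cyclopentenyl (Z)-enynyl ether; it relays the bought carbinol configuration to C-1 and C-10.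
4. The cyclopentenol comes from (S)-terpinen-4-ol (ozonolysis, aldol ring contraction, decarbonylation); the six-carbon side chain from (Z)-3-methylpent-2-en-4-yn-1-ol.
5. Ring order: cyclopentene first, then cycloheptene and isoxazoline together, then the isoxazoline is opened.

**Assumptions**
- The SMILES is read literally: a cis-fused hydroazulene, (1R,4R,5S,6S,10R) in daucane numbering. Atoms are written C-n: C-1 angular methyl carbon, C-2/C-3 ring CH2, C-4 isopropyl carbinol, C-5 ring-fusion CH, C-6 CH–O-aroyl, C-7 CH2, C-8 C(CH3)=, C-9 =CH, C-10 CH–O-tigloyl.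
- (S)-(+)-Terpinen-4-ol is used as the single enantiomer; commercial grades may be only enantio-enriched, and the route inherits whatever purity is bought. (Z)-3-Methylpent-2-en-4-yn-1-ol, tigloyl chloride and 4-acetoxybenzoyl chloride are bought.

**Route**

Step 1
Reactants: 1 (S)-(+)-terpinen-4-ol, (1S)-4-methyl-1-(propan-2-yl)cyclohex-3-en-1-ol
Product: 2 (3S)-3-hydroxy-6-oxo-3-(propan-2-yl)heptanal
Conditions: O3, CH2Cl2, −78 °C; then Me2S, −78 °C to rt
Reagents that add atoms: ozone, [O-][O+]=O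
Why: Ozonolysis with reductive work-up cleaves the only C=C to the keto aldehyde and leaves the bought tertiary carbinol stereocentre untouched.

Step 2
Reactants: 2 (3S)-3-hydroxy-6-oxo-3-(propan-2-yl)heptanal
Product: 3 (5R)-5-hydroxy-2-methyl-5-(propan-2-yl)cyclopent-1-ene-1-carbaldehyde
Conditions: Bn2NH·CF3CO2H (0.3 equiv), toluene, 50 °C
Reagents that add atoms: none
Why: Amine-salt-catalysed intramolecular aldol condensation (aldehyde enamine onto the methyl ketone, then loss of the new aldol hydroxyl) closes the cyclopentene; the carbinol centre is not involved and its label changes from S to R only through CIP priorities.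

Step 3
Reactants: 3 (5R)-5-hydroxy-2-methyl-5-(propan-2-yl)cyclopent-1-ene-1-carbaldehyde
Product: 4 (1R)-3-methyl-1-(propan-2-yl)cyclopent-2-en-1-ol
Conditions: RhCl(PPh3)3 (1.1 equiv), toluene, 110 °C
Reagents that add atoms: none
Why: Tsuji–Wilkinson decarbonylation replaces CHO by H without moving the alkene, giving the tertiary allylic alcohol whose carbinol carbon is the only stereocentre.

Step 4
Reactants: 5 (2Z)-3-methylpent-2-en-4-yn-1-ol
Product: 6 (3Z)-5-bromo-3-methylpent-3-en-1-yne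
Conditions: PBr3 (0.4 equiv), pyridine (cat.), Et2O, −10 to 0 °C; used at once
Reagents that add atoms: phosphorus tribromide, BrP(Br)Br
Why: SN2 bromination of the primary allylic alcohol at low temperature keeps the Z-alkene and the alkyne.

Step 5
Reactants: 4 (1R)-3-methyl-1-(propan-2-yl)cyclopent-2-en-1-ol; 6 (3Z)-5-bromo-3-methylpent-3-en-1-yne
Product: 7 (3R)-1-methyl-3-{[(2Z)-3-methylpent-2-en-4-yn-1-yl]oxy}-3-(propan-2-yl)cyclopent-1-ene
Conditions: KH (1.2 equiv), THF, 0 °C; then 6, Bu4NI (cat.), 0 °C to rt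
Reagents that add atoms: none
Why: Williamson etherification of the potassium tertiary alkoxide with the reactive allylic bromide; no bond to the stereocentre is broken.

Step 6
Reactants: 7 (3R)-1-methyl-3-{[(2Z)-3-methylpent-2-en-4-yn-1-yl]oxy}-3-(propan-2-yl)cyclopent-1-ene
Product: 8 (1R,2Z)-3-methyl-1-[(1R)-1-methyl-3-(propan-2-yl)cyclopent-2-en-1-yl]pent-2-en-4-yn-1-ol
Conditions: n-BuLi (2.3 equiv), THF, −78 to −30 °C; then H2O
Reagents that add atoms: none
Why: [2,3]-Wittig rearrangement: after the acetylide forms, the lithiated O–CH carbon (C-10) bonds to C-1 suprafacially on the face the ether oxygen leaves, so the carbinol chirality is transferred to the quaternary centre (1R) as the old carbinol carbon becomes C-4 of the C-4=C-5 alkene, and the envelope transition state with the enynyl group exo is expected to give (10R).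

Step 7
Reactants: 8 (1R,2Z)-3-methyl-1-[(1R)-1-methyl-3-(propan-2-yl)cyclopent-2-en-1-yl]pent-2-en-4-yn-1-ol
Product: 9 (1R,2Z)-3-methyl-1-[(1R)-1-methyl-3-(propan-2-yl)cyclopent-2-en-1-yl]pent-2-en-4-yn-1-yl (2E)-2-methylbut-2-enoate
Conditions: tigloyl chloride (1.5 equiv), Et3N, DMAP (cat.), CH2Cl2, 0 °C to rt
Reagents that add atoms: (2E)-2-methylbut-2-enoyl chloride (tigloyl chloride), C/C=C(\C)C(Cl)=O
Why: DMAP-catalysed acylation of the only hydroxyl group; the E-tiglate is the stable isomer and no stereocentre is touched.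

Step 8
Reactants: 9 (1R,2Z)-3-methyl-1-[(1R)-1-methyl-3-(propan-2-yl)cyclopent-2-en-1-yl]pent-2-en-4-yn-1-yl (2E)-2-methylbut-2-enoate
Product: 12 (1R,2Z,5E)-5-(hydroxyimino)-3-methyl-1-[(1R)-1-methyl-3-(propan-2-yl)cyclopent-2-en-1-yl]pent-2-en-1-yl (2E)-2-methylbut-2-enoate, via dienylborane 10 (not isolated), via aldehyde 11 (not isolated)
Conditions: Cy2BH (1.3 equiv), THF, 0 °C; 30% H2O2, pH 7 buffer (NaH2PO4/Na2HPO4), 0 °C; then NH2OH·HCl, NaOAc, EtOH, rt
Reagents that add atoms: hydroxylamine hydrochloride, [NH3+]O.[Cl-]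
Why: Anti-Markovnikov hydroboration–oxidation of the terminal alkyne with a hindered dialkylborane (the trisubstituted alkenes and the conjugated ester react far more slowly) gives the β,γ-unsaturated aldehyde, which is trapped at once by oxime condensation before it can move into conjugation.

Step 9
Reactants: 12 (1R,2Z,5E)-5-(hydroxyimino)-3-methyl-1-[(1R)-1-methyl-3-(propan-2-yl)cyclopent-2-en-1-yl]pent-2-en-1-yl (2E)-2-methylbut-2-enoate
Product: 15 cis-fused daucane isoxazoline (C-6=N–O–C-4 across C-4/C-5/C-6; 8-ene; 10-O-tigloyl; (1R,4R,5S,10R)), via hydroximoyl chloride 13 (not isolated), via nitrile oxide 14 (not isolated)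
Conditions: aq NaOCl (2 equiv), CH2Cl2, 0 °C to rt, 0.005 M, slow addition
Reagents that add atoms: none
Why: Intramolecular nitrile oxide–alkene 1,3-dipolar cycloaddition: the tether on C-1 delivers the dipole to the cyclopentene face it stands on, so the seven-membered ring closes cis-fused at C-5–C-6 with oxygen on the more substituted C-4, which sets C-4 (R) and C-5 (S) from C-1.

Step 10
Reactants: 15 cis-fused daucane isoxazoline
Product: 16 (1R,4R,5R,10R)-4-hydroxy-6-oxodauc-8-en-10-yl (2E)-2-methylbut-2-enoate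
Conditions: Mo(CO)6 (1.2 equiv), MeCN/H2O (15:1), 80 °C
Reagents that add atoms: water, O
Why: Mo(CO)6-mediated reductive N–O cleavage and hydrolysis of the β-hydroxy imine unmask the β-hydroxy ketone under neutral conditions that spare both alkenes and the ester; no centre changes geometry (C-5 becomes R by CIP only).

Step 11
Reactants: 16 (1R,4R,5R,10R)-4-hydroxy-6-oxodauc-8-en-10-yl (2E)-2-methylbut-2-enoate
Product: 17 (1R,4R,5S,6S,10R)-4,6-dihydroxydauc-8-en-10-yl (2E)-2-methylbut-2-enoate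
Conditions: Me4NBH(OAc)3 (5 equiv), MeCN/AcOH (1:1), −25 °C
Reagents that add atoms: none
Why: Evans–Saksena hydroxyl-directed reduction: the acetoxyborohydride bound to the tertiary C-4–OH delivers hydride to the C-6 face lying under that hydroxyl, so the new C-6–OH points to the opposite face (6S).

Step 12
Reactants: 17 (1R,4R,5S,6S,10R)-4,6-dihydroxydauc-8-en-10-yl (2E)-2-methylbut-2-enoate
Product: 18 (1R,4R,5S,6S,10R)-4-hydroxy-10-{[(2E)-2-methylbut-2-enoyl]oxy}dauc-8-en-6-yl 4-acetoxybenzoate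
Conditions: 4-acetoxybenzoyl chloride (1.3 equiv), pyridine, DMAP (cat.), CH2Cl2, 0 °C to rt
Reagents that add atoms: 4-acetoxybenzoyl chloride, CC(=O)Oc1ccc(cc1)C(Cl)=O
Why: Acylation of the secondary C-6–OH (the tertiary C-4–OH does not react) with the phenol-protected acid chloride, with retention at C-6.

Step 13
Reactants: 18 (1R,4R,5S,6S,10R)-4-hydroxy-10-{[(2E)-2-methylbut-2-enoyl]oxy}dauc-8-en-6-yl 4-acetoxybenzoate
Product: 19 (1R,4R,5S,6S,10R)-4-hydroxy-10-{[(2E)-2-methylbut-2-enoyl]oxy}dauc-8-en-6-yl 4-hydroxybenzoate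
Conditions: pyrrolidine (1.5 equiv), THF, 0 °C
Reagents that add atoms: none
Why: Chemoselective aminolysis of the aryl acetate, which is far more electrophilic than the alkyl tiglate and benzoate esters, frees the phenol and gives the target.

**Compound list**
1 | (S)-(+)-terpinen-4-ol, (1S)-4-methyl-1-(propan-2-yl)cyclohex-3-en-1-ol | CC1=CC[C@@](O)(CC1)C(C)C | starting material
2 | (3S)-3-hydroxy-6-oxo-3-(propan-2-yl)heptanal | O=CC[C@@](O)(CCC(C)=O)C(C)C | intermediate
3 | (5R)-5-hydroxy-2-methyl-5-(propan-2-yl)cyclopent-1-ene-1-carbaldehyde | CC(C)[C@]1(O)CCC(C)=C1C=O | intermediate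
4 | (1R)-3-methyl-1-(propan-2-yl)cyclopent-2-en-1-ol | CC(C)[C@]1(O)CCC(C)=C1 | intermediate
5 | (2Z)-3-methylpent-2-en-4-yn-1-ol | C#C/C(C)=C\CO | starting material
6 | (3Z)-5-bromo-3-methylpent-3-en-1-yne | C#C/C(C)=C\CBr | intermediate
7 | (3R)-1-methyl-3-{[(2Z)-3-methylpent-2-en-4-yn-1-yl]oxy}-3-(propan-2-yl)cyclopent-1-ene | CC(C)[C@]1(OC/C=C(C)\C#C)CCC(C)=C1 | intermediate
8 | (1R,2Z)-3-methyl-1-[(1R)-1-methyl-3-(propan-2-yl)cyclopent-2-en-1-yl]pent-2-en-4-yn-1-ol | O[C@@H]([C@]1(C)CCC(C(C)C)=C1)/C=C(C)\C#C | intermediate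
9 | (1R,2Z)-3-methyl-1-[(1R)-1-methyl-3-(propan-2-yl)cyclopent-2-en-1-yl]pent-2-en-4-yn-1-yl (2E)-2-methylbut-2-enoate | C/C=C(\C)C(=O)O[C@@H]([C@]1(C)CCC(C(C)C)=C1)/C=C(C)\C#C | intermediate
10 | (1R,2Z,4E)-5-(dicyclohexylboranyl)-3-methyl-1-[(1R)-1-methyl-3-(propan-2-yl)cyclopent-2-en-1-yl]penta-2,4-dien-1-yl (2E)-2-methylbut-2-enoate | C/C=C(\C)C(=O)O[C@@H]([C@]1(C)CCC(C(C)C)=C1)/C=C(C)\C=C\B(C2CCCCC2)C3CCCCC3 | intermediate (not isolated)
11 | (1R,2Z)-3-methyl-1-[(1R)-1-methyl-3-(propan-2-yl)cyclopent-2-en-1-yl]-5-oxopent-2-en-1-yl (2E)-2-methylbut-2-enoate | C/C=C(\C)C(=O)O[C@@H]([C@]1(C)CCC(C(C)C)=C1)/C=C(C)\CC=O | intermediate (not isolated)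
12 | (1R,2Z,5E)-5-(hydroxyimino)-3-methyl-1-[(1R)-1-methyl-3-(propan-2-yl)cyclopent-2-en-1-yl]pent-2-en-1-yl (2E)-2-methylbut-2-enoate | C/C=C(\C)C(=O)O[C@@H]([C@]1(C)CCC(C(C)C)=C1)/C=C(C)\C/C=N/O | intermediate
13 | (1R,2Z,5Z)-5-chloro-5-(hydroxyimino)-3-methyl-1-[(1R)-1-methyl-3-(propan-2-yl)cyclopent-2-en-1-yl]pent-2-en-1-yl (2E)-2-methylbut-2-enoate | C/C=C(\C)C(=O)O[C@@H]([C@]1(C)CCC(C(C)C)=C1)/C=C(C)\C/C(Cl)=N/O | intermediate (not isolated)
14 | (3Z,5R)-3-methyl-5-[(1R)-1-methyl-3-(propan-2-yl)cyclopent-2-en-1-yl]-5-{[(2E)-2-methylbut-2-enoyl]oxy}pent-3-enenitrile oxide | C/C=C(\C)C(=O)O[C@@H]([C@]1(C)CCC(C(C)C)=C1)/C=C(C)\CC#[N+][O-] | intermediate (not isolated)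
15 | cis-fused daucane isoxazoline: C-6 is C=N and the N–O oxygen is bonded to C-4; 8-ene; 1-methyl; 4-isopropyl; 10-O-[(2E)-2-methylbut-2-enoyl]; (1R,4R,5S,10R) | C/C=C(\C)C(=O)O[C@@H]1C=C(C)CC(=NO3)[C@@H]2[C@@]1(C)CC[C@@]23C(C)C | intermediate
16 | (1R,4R,5R,10R)-4-hydroxy-6-oxodauc-8-en-10-yl (2E)-2-methylbut-2-enoate, cis-fused | C/C=C(\C)C(=O)O[C@@H]1C=C(C)CC(=O)[C@@H]2[C@@]1(C)CC[C@@]2(O)C(C)C | intermediate
17 | (1R,4R,5S,6S,10R)-4,6-dihydroxydauc-8-en-10-yl (2E)-2-methylbut-2-enoate, cis-fused | C/C=C(\C)C(=O)O[C@@H]1C=C(C)C[C@H](O)[C@@H]2[C@@]1(C)CC[C@@]2(O)C(C)C | intermediate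
18 | (1R,4R,5S,6S,10R)-4-hydroxy-10-{[(2E)-2-methylbut-2-enoyl]oxy}dauc-8-en-6-yl 4-acetoxybenzoate | C/C=C(\C)C(=O)O[C@@H]1C=C(C)C[C@H](OC(=O)c2ccc(OC(C)=O)cc2)[C@@H]2[C@@]1(C)CC[C@@]2(O)C(C)C | intermediate
19 | (1R,4R,5S,6S,10R)-4-hydroxy-10-{[(2E)-2-methylbut-2-enoyl]oxy}dauc-8-en-6-yl 4-hydroxybenzoate; as azulene: (3R,3aS,4S,8R,8aR)-3-hydroxy-6,8a-dimethyl-8-{[(2E)-2-methylbut-2-enoyl]oxy}-3-(propan-2-yl)-1,2,3,3a,4,5,8,8a-octahydroazulen-4-yl 4-hydroxybenzoate | C/C=C(\C)C(=O)O[C@@H]1C=C(C)C[C@H](OC(=O)c2ccc(O)cc2)[C@@H]2[C@@]1(C)CC[C@@]2(O)C(C)C | target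

**Step count**
Total: 13 steps. Longest linear sequence: 12 steps (steps 1–3 and 5–13, from 1 to 19); step 4 prepares the side-chain bromide separately.

**Three steps most likely to fail, with fallbacks**

Step 3 (decarbonylation). The enal is tetrasubstituted and hindered, and the tertiary allylic alcohol may dehydrate at the temperature needed. The fallback sets out from 3 and comes back at 4. A Baeyer–Villiger oxidation of the enal (30% H2O2, catalytic SeO2, CH2Cl2, rt) gives the enol formate (5R)-5-hydroxy-2-methyl-5-(propan-2-yl)cyclopent-1-en-1-yl formate F1. MeLi (3.2 equiv, THF, −78 to 0 °C) cleaves the formate to the regiodefined lithium enolate, which is trapped with N-(5-chloropyridin-2-yl)bis(trifluoromethanesulfonyl)imide as the enol triflate (5R)-5-hydroxy-2-methyl-5-(propan-2-yl)cyclopent-1-en-1-yl trifluoromethanesulfonate F2. Palladium-catalysed formate reduction (Pd(OAc)2, PPh3, Bu3N, HCO2H, DMF, 60 °C) replaces the triflate by hydrogen and gives 4.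

Step 6 ([2,3]-Wittig rearrangement). The second lithiation next to an acetylide may be sluggish, and the C-10 configuration rests on a transition-state preference rather than on a stereospecific event. The fallback sets out from 7 and comes back at 9. The rearrangement is run as written and the unwanted epimer, (1S,2Z)-3-methyl-1-[(1R)-1-methyl-3-(propan-2-yl)cyclopent-2-en-1-yl]pent-2-en-4-yn-1-ol F3, is separated. It is esterified under Mitsunobu conditions (tiglic acid, PPh3, DIAD, toluene, 0 °C); the SN2 inversion at C-10 gives 9 directly, so both epimers converge and step 7 serves only the 10R fraction.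

Step 9 (seven-ring nitrile oxide cycloaddition). Closing a seven-membered ring is slow enough that furoxan dimerisation or oxidation by hypochlorite can compete. The fallback sets out from 9 and comes back at 15. Hydroboration–oxidation as in step 8 with in-flask reduction (Cy2BH; H2O2, pH 7; then NaBH4, MeOH, 0 °C) gives the primary alcohol (1R,2Z)-5-hydroxy-3-methyl-1-[(1R)-1-methyl-3-(propan-2-yl)cyclopent-2-en-1-yl]pent-2-en-1-yl (2E)-2-methylbut-2-enoate F4. I2, PPh3 and imidazole (CH2Cl2, 0 °C) give the iodide, the 5-iodo analogue of F4, F5; NaNO2 with phloroglucinol in DMF gives the primary nitro compound, the 5-nitro analogue of F4, F6. Mukaiyama dehydration (PhNCO, catalytic Et3N, toluene, 60 °C, syringe pump) releases nitrile oxide 14 slowly and without any oxidant, and it cyclises to 15.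

**Further compounds**
F1 | step 3 | (5R)-5-hydroxy-2-methyl-5-(propan-2-yl)cyclopent-1-en-1-yl formate | CC(C)[C@]1(O)CCC(C)=C1OC=O
F2 | step 3 | (5R)-5-hydroxy-2-methyl-5-(propan-2-yl)cyclopent-1-en-1-yl trifluoromethanesulfonate | CC(C)[C@]1(O)CCC(C)=C1OS(=O)(=O)C(F)(F)F
F3 | step 6 | (1S,2Z)-3-methyl-1-[(1R)-1-methyl-3-(propan-2-yl)cyclopent-2-en-1-yl]pent-2-en-4-yn-1-ol | O[C@H]([C@]1(C)CCC(C(C)C)=C1)/C=C(C)\C#C
F4 | step 9 | (1R,2Z)-5-hydroxy-3-methyl-1-[(1R)-1-methyl-3-(propan-2-yl)cyclopent-2-en-1-yl]pent-2-en-1-yl (2E)-2-methylbut-2-enoate | C/C=C(\C)C(=O)O[C@@H]([C@]1(C)CCC(C(C)C)=C1)/C=C(C)\CCO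
F5 | step 9 | (1R,2Z)-5-iodo-3-methyl-1-[(1R)-1-methyl-3-(propan-2-yl)cyclopent-2-en-1-yl]pent-2-en-1-yl (2E)-2-methylbut-2-enoate | C/C=C(\C)C(=O)O[C@@H]([C@]1(C)CCC(C(C)C)=C1)/C=C(C)\CCI
F6 | step 9 | (1R,2Z)-3-methyl-1-[(1R)-1-methyl-3-(propan-2-yl)cyclopent-2-en-1-yl]-5-nitropent-2-en-1-yl (2E)-2-methylbut-2-enoate | C/C=C(\C)C(=O)O[C@@H]([C@]1(C)CCC(C(C)C)=C1)/C=C(C)\CC[N+](=O)[O-]
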